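**Strategy.** The furofuran is numbered C1–O2–C3–C3a–C4–O5–C6–C6a (ring A: C3a, C4, O5, C6, C6a, guaiacyl on C6; ring B: C6a, C1, O2, C3, C3a, veratryl on C3). The route rests on cutting C3a–C6a and O2–C3 together. Ring B holds a tertiary carbinol (C6a) 1,3 to a para-alkoxybenzylic ether carbon (C3), the retron of a ketone–styrene Prins addition whose benzylic cation is trapped by the oxygen on C1. One Lewis-acid operation on an acyclic (R)-α-cinnamyloxy ketone closes ring A through C–C bond formation and then, last, ring B through C–O bond formation, setting C3, C3a and C6a from C6.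

Key step: step 6

Assumption: (E)-3,4-dimethoxycinnamyl alcohol 6 and stannane 10 are taken as commercially available, and for each chiral catalyst the antipode that delivers the stated configuration is meant.

Step 1
Reactants: 1 methyl (4-hydroxy-3-methoxyphenyl)acetate; 2 chlorotriisopropylsilane
Product: 3 methyl [3-methoxy-4-(triisopropylsilyloxy)phenyl]acetate
Conditions: imidazole, DMF, rt
Reagents that add atoms: chlorotriisopropylsilane (2), CC(C)[Si](Cl)(C(C)C)C(C)C
Why: Imidazole-promoted O-silylation of the only acidic hydroxyl; the triisopropylsilyl ether masks the phenol O–H from the carbene of step 3 and should withstand DBU, Grignard and organolithium reagents.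

Step 2
Reactants: 3 methyl [3-methoxy-4-(triisopropylsilyloxy)phenyl]acetate; 4 4-acetamidobenzenesulfonyl azide
Product: 5 methyl 2-diazo-2-[3-methoxy-4-(triisopropylsilyloxy)phenyl]acetate
Conditions: DBU, MeCN, 0 °C to rt
Reagents that add atoms: 4-acetamidobenzenesulfonyl azide (4), CC(=O)Nc1ccc(cc1)S(=O)(=O)N=[N+]=[N-]
Why: Regitz diazo transfer: DBU forms the benzylic ester enolate, which takes the two terminal nitrogens of the sulfonyl azide and expels the sulfonamide.

Step 3
Reactants: 5 methyl 2-diazo-2-[3-methoxy-4-(triisopropylsilyloxy)phenyl]acetate; 6 (E)-3-(3,4-dimethoxyphenyl)prop-2-en-1-ol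
Product: 7 methyl (R)-2-{[(E)-3-(3,4-dimethoxyphenyl)prop-2-en-1-yl]oxy}-2-[3-methoxy-4-(triisopropylsilyloxy)phenyl]acetate
Conditions: FeCl2·4H2O (5 mol%), chiral spiro bis(oxazoline) ligand SpiroBox (6 mol%, antipode giving R), NaB[3,5-(CF3)2C6H3]4 (6 mol%), CHCl3, 40 °C, slow addition of 5
Reagents that add atoms: none
Why: Enantioselective iron-carbene O–H insertion: the alcohol adds to the electrophilic iron carbene and the ligand-controlled 1,2-proton shift of the metal-bound ylide sets C6 as R, O–H insertion of alcohols being much faster than cyclopropanation of the styrene.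

Step 4
Reactants: 7 methyl (R)-2-{[(E)-3-(3,4-dimethoxyphenyl)prop-2-en-1-yl]oxy}-2-[3-methoxy-4-(triisopropylsilyloxy)phenyl]acetate; 8 N,O-dimethylhydroxylamine hydrochloride
Product: 9 (R)-2-{[(E)-3-(3,4-dimethoxyphenyl)prop-2-en-1-yl]oxy}-N-methoxy-N-methyl-2-[3-methoxy-4-(triisopropylsilyloxy)phenyl]acetamide
Conditions: i-PrMgCl, THF, −20 °C; then aq. NH4Cl
Reagents that add atoms: N,O-dimethylhydroxylamine hydrochloride (8), CNOC.Cl
Why: Weinreb amide formation by aminolysis of the methyl ester with the chloromagnesium amide at low temperature, conditions under which O-alkyl mandelate stereocentres should stay intact.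

Step 5
Reactants: 9 (R)-2-{[(E)-3-(3,4-dimethoxyphenyl)prop-2-en-1-yl]oxy}-N-methoxy-N-methyl-2-[3-methoxy-4-(triisopropylsilyloxy)phenyl]acetamide; 10 tributyl[(methoxymethoxy)methyl]stannane
Product: 11 (R)-1-{[(E)-3-(3,4-dimethoxyphenyl)prop-2-en-1-yl]oxy}-3-(methoxymethoxy)-1-[3-methoxy-4-(triisopropylsilyloxy)phenyl]propan-2-one
Conditions: 10, n-BuLi, THF, −78 °C; then 9, −78 °C; then AcOH, −78 °C
Reagents that add atoms: tributyl[(methoxymethoxy)methyl]stannane (10), CCCC[Sn](CCCC)(CCCC)COCOC
Why: Weinreb ketone synthesis with an α-alkoxymethyllithium from tin–lithium exchange: the chelated tetrahedral adduct stops at the ketone stage and is protonated cold, so the ketone never meets base and C6 should keep its configuration.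

Step 6
Reactants: 11 (R)-1-{[(E)-3-(3,4-dimethoxyphenyl)prop-2-en-1-yl]oxy}-3-(methoxymethoxy)-1-[3-methoxy-4-(triisopropylsilyloxy)phenyl]propan-2-one
Product: 13 (1S,2R,5R,6S)-6-(3,4-dimethoxyphenyl)-2-[3-methoxy-4-(triisopropylsilyloxy)phenyl]-3,7-dioxabicyclo[3.3.0]octan-1-ol, via ring-A benzylic cation 12 (not isolated)
Conditions: SnCl4 (1.2 equiv), 2,6-di-tert-butyl-4-methylpyridine (0.3 equiv), CH2Cl2 (0.01 M), −78 to −40 °C; then sat. aq. NaHCO3 at −40 °C
Reagents that add atoms: none
Why: Proposed new method: SnCl4 chelates the α,α'-dioxygenated ketone and the electron-rich E-styrene attacks C6a through C3a (Prins addition, 5-exo-trig for both the C=C and the C=O, closing ring A), giving the para-methoxybenzylic cation 12 at C3, which is captured by the methoxymethyl ether oxygen on C1 (5-exo-trig onto the exocyclic cation, closing ring B) with loss of the methoxymethyl group as MeOCH2Cl. The closest known reaction types are the Lewis-acid carbonyl–olefin Prins cyclisation that opens carbonyl–olefin metathesis, its interrupted variants that stop at the benzylic cation, and Prins cyclisations terminated by a tethered oxygen nucleophile; an α-alkoxy ketone with an ether terminator has not been shown. C3a and C6a are set in the C–C bond formation by a chair-like transition state with the C6 aryl group pseudo-equatorial (side chain on C3a trans to that aryl group), and only the C6a epimer whose CH2O arm is cis to the cationic side chain can close the cis-fused ring B, while the other can only revert by retro-Prins fragmentation. C3 is set in the C–O closure, where the veratryl group should take the exo position on the convex face, as in quinone-methide closures to pinoresinol-type lignans. The step needs the Prins addition to outrun ionisation of the cinnamylic C4–O5 bond, oligomerisation of the styrene and the metathesis pathway: low temperature, high dilution and the hindered pyridine serve the first two, and the lack of any cation-stabilising group on C6a (two β-oxygens) disfavours oxetane opening towards metathesis. Epimerisation of the two benzylic ether carbons is avoided by quenching cold.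

Step 7
Reactants: 13 (1S,2R,5R,6S)-6-(3,4-dimethoxyphenyl)-2-[3-methoxy-4-(triisopropylsilyloxy)phenyl]-3,7-dioxabicyclo[3.3.0]octan-1-ol; 14 acetic anhydride
Product: 15 (1S,2R,5R,6S)-6-(3,4-dimethoxyphenyl)-2-[3-methoxy-4-(triisopropylsilyloxy)phenyl]-3,7-dioxabicyclo[3.3.0]octan-1-yl acetate
Conditions: Ac2O, DMAP, Et3N, CH2Cl2, 40 °C
Reagents that add atoms: acetic anhydride (14), CC(=O)OC(C)=O
Why: DMAP-catalysed acylation (acylpyridinium) of the hindered bridgehead tertiary alcohol, the only free hydroxyl in 13.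

Step 8
Reactants: 15 (1S,2R,5R,6S)-6-(3,4-dimethoxyphenyl)-2-[3-methoxy-4-(triisopropylsilyloxy)phenyl]-3,7-dioxabicyclo[3.3.0]octan-1-yl acetate
Product: 16 (1S,2R,5R,6S)-6-(3,4-dimethoxyphenyl)-2-(4-hydroxy-3-methoxyphenyl)-3,7-dioxabicyclo[3.3.0]octan-1-yl acetate
Conditions: Bu4NF, AcOH, THF, 0 °C
Reagents that add atoms: none
Why: Fluoride-induced cleavage of the aryl silyl ether, buffered with AcOH so that the phenoxide is protonated at once and the tertiary acetate and the benzylic ethers should stay untouched.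

**Compound list**

1 | methyl (4-hydroxy-3-methoxyphenyl)acetate | COC(=O)Cc1ccc(O)c(OC)c1 | starting material
2 | chlorotriisopropylsilane | CC(C)[Si](Cl)(C(C)C)C(C)C | starting material
3 | methyl [3-methoxy-4-(triisopropylsilyloxy)phenyl]acetate | COC(=O)Cc1ccc(O[Si](C(C)C)(C(C)C)C(C)C)c(OC)c1 | intermediate
4 | 4-acetamidobenzenesulfonyl azide | CC(=O)Nc1ccc(cc1)S(=O)(=O)N=[N+]=[N-] | starting material
5 | methyl 2-diazo-2-[3-methoxy-4-(triisopropylsilyloxy)phenyl]acetate | COC(=O)C(=[N+]=[N-])c1ccc(O[Si](C(C)C)(C(C)C)C(C)C)c(OC)c1 | intermediate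
6 | (E)-3-(3,4-dimethoxyphenyl)prop-2-en-1-ol | COc1ccc(/C=C/CO)cc1OC | starting material
7 | methyl (R)-2-{[(E)-3-(3,4-dimethoxyphenyl)prop-2-en-1-yl]oxy}-2-[3-methoxy-4-(triisopropylsilyloxy)phenyl]acetate | COC(=O)[C@H](OC/C=C/c1ccc(OC)c(OC)c1)c1ccc(O[Si](C(C)C)(C(C)C)C(C)C)c(OC)c1 | intermediate
8 | N,O-dimethylhydroxylamine hydrochloride | CNOC.Cl | starting material
9 | (R)-2-{[(E)-3-(3,4-dimethoxyphenyl)prop-2-en-1-yl]oxy}-N-methoxy-N-methyl-2-[3-methoxy-4-(triisopropylsilyloxy)phenyl]acetamide | CON(C)C(=O)[C@H](OC/C=C/c1ccc(OC)c(OC)c1)c1ccc(O[Si](C(C)C)(C(C)C)C(C)C)c(OC)c1 | intermediate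
10 | tributyl[(methoxymethoxy)methyl]stannane | CCCC[Sn](CCCC)(CCCC)COCOC | starting material
11 | (R)-1-{[(E)-3-(3,4-dimethoxyphenyl)prop-2-en-1-yl]oxy}-3-(methoxymethoxy)-1-[3-methoxy-4-(triisopropylsilyloxy)phenyl]propan-2-one | COCOCC(=O)[C@H](OC/C=C/c1ccc(OC)c(OC)c1)c1ccc(O[Si](C(C)C)(C(C)C)C(C)C)c(OC)c1 | intermediate
12 | ring-A benzylic cation: trichlorostannyl alkoxide of (2R,3S,4S)-3-[(methoxymethoxy)methyl]-2-[3-methoxy-4-(triisopropylsilyloxy)phenyl]tetrahydrofuran-3-ol carrying the (3,4-dimethoxyphenyl)methylium group on C4, chloride counter-ion | COc1cc([C@H]2OC[C@H]([CH+]c3ccc(OC)c(OC)c3)[C@@]2(COCOC)O[Sn](Cl)(Cl)Cl)ccc1O[Si](C(C)C)(C(C)C)C(C)C.[Cl-] | intermediate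
13 | (1S,2R,5R,6S)-6-(3,4-dimethoxyphenyl)-2-[3-methoxy-4-(triisopropylsilyloxy)phenyl]-3,7-dioxabicyclo[3.3.0]octan-1-ol | COc1cc([C@H]2OC[C@@H]3[C@@H](c4ccc(OC)c(OC)c4)OC[C@]23O)ccc1O[Si](C(C)C)(C(C)C)C(C)C | intermediate
14 | acetic anhydride | CC(=O)OC(C)=O | starting material
15 | (1S,2R,5R,6S)-6-(3,4-dimethoxyphenyl)-2-[3-methoxy-4-(triisopropylsilyloxy)phenyl]-3,7-dioxabicyclo[3.3.0]octan-1-yl acetate | COc1cc([C@H]2OC[C@@H]3[C@@H](c4ccc(OC)c(OC)c4)OC[C@]23OC(C)=O)ccc1O[Si](C(C)C)(C(C)C)C(C)C | intermediate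
16 | (1S,2R,5R,6S)-6-(3,4-dimethoxyphenyl)-2-(4-hydroxy-3-methoxyphenyl)-3,7-dioxabicyclo[3.3.0]octan-1-yl acetate | COc1cc([C@H]2OC[C@@H]3[C@@H](c4ccc(OC)c(OC)c4)OC[C@]23OC(C)=O)ccc1O | target

Total step count: 8. Longest linear sequence: 8 steps (1 to 16).

**Steps most likely to fail**

Step 6. Lewis-acid ionisation of the cinnamylic C–O bond or cationic oligomerisation of the styrene may outrun the ketone–olefin addition, and the benzylic ether carbons may epimerise under the acid. Fallback with known chemistry, setting out from 11 and coming back at 13: a ketyl–olefin cyclisation with SmI2/HMPA/t-BuOH in THF at −78 °C should close ring A alone (5-exo, hydroxyl trans to the new benzyl group, C6 aryl trans to it) and give (2R,3S,4S)-4-(3,4-dimethoxybenzyl)-3-[(methoxymethoxy)methyl]-2-[3-methoxy-4-(triisopropylsilyloxy)phenyl]tetrahydrofuran-3-ol F1. Removal of the methoxymethyl group with ZnBr2/n-PrSH in CH2Cl2 at 0 °C should give (2R,3S,4S)-4-(3,4-dimethoxybenzyl)-3-(hydroxymethyl)-2-[3-methoxy-4-(triisopropylsilyloxy)phenyl]tetrahydrofuran-3-ol F2. DDQ in CH2Cl2 over 4 Å sieves at 0 °C should then oxidise the veratrylic CH2 to the benzylic cation, which the primary hydroxyl captures to close ring B last and return to 13.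

Step 3. The allylic oxonium ylide may undergo a [2,3]-shift, the carbene may cyclopropanate the styrene, or the proton shift may lose enantiocontrol with the electron-rich aryl group. Fallback, setting out from 5 and coming back at 7: oxidation of the diazo group with dimethyldioxirane (acetone, 0 °C) should give methyl 2-[3-methoxy-4-(triisopropylsilyloxy)phenyl]-2-oxoacetate F3. Transfer hydrogenation with RuCl[(S,S)-TsDPEN](p-cymene) and HCO2H/Et3N should give methyl (R)-2-hydroxy-2-[3-methoxy-4-(triisopropylsilyloxy)phenyl]acetate F4. O-Alkylation under non-basic conditions with Ag2O in Et2O and (E)-4-(3-bromoprop-1-en-1-yl)-1,2-dimethoxybenzene F5, made from 6 with PBr3, should return to 7 without racemisation.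

Step 5. The basic organolithium may deprotonate the α-aryl α-alkoxy amide, leading to racemisation or a [2,3]-Wittig shift of the cinnamyl group. Fallback, setting out from 3 and coming back at 11: the order is reversed so that no carbanion meets the stereocentre. Aminolysis of 3 (MeNH(OMe)·HCl, i-PrMgCl) should give N-methoxy-N-methyl-2-[3-methoxy-4-(triisopropylsilyloxy)phenyl]acetamide F6. Addition of (methoxymethoxy)methyllithium should give 1-(methoxymethoxy)-3-[3-methoxy-4-(triisopropylsilyloxy)phenyl]propan-2-one F7. Diazo transfer (4, DBU) should give 1-diazo-3-(methoxymethoxy)-1-[3-methoxy-4-(triisopropylsilyloxy)phenyl]propan-2-one F8. Enantioselective O–H insertion with 6 under Rh2(O2CCPh3)4 and a chiral spiro phosphoric acid as proton shuttle should then set C6 and give 11.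

**Further compounds**

F1 | step 6 | (2R,3S,4S)-4-(3,4-dimethoxybenzyl)-3-[(methoxymethoxy)methyl]-2-[3-methoxy-4-(triisopropylsilyloxy)phenyl]tetrahydrofuran-3-ol | COc1cc([C@H]2OC[C@H](Cc3ccc(OC)c(OC)c3)[C@@]2(COCOC)O)ccc1O[Si](C(C)C)(C(C)C)C(C)C
F2 | step 6 | (2R,3S,4S)-4-(3,4-dimethoxybenzyl)-3-(hydroxymethyl)-2-[3-methoxy-4-(triisopropylsilyloxy)phenyl]tetrahydrofuran-3-ol | COc1cc([C@H]2OC[C@H](Cc3ccc(OC)c(OC)c3)[C@@]2(CO)O)ccc1O[Si](C(C)C)(C(C)C)C(C)C
F3 | step 3 | methyl 2-[3-methoxy-4-(triisopropylsilyloxy)phenyl]-2-oxoacetate | COC(=O)C(=O)c1ccc(O[Si](C(C)C)(C(C)C)C(C)C)c(OC)c1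
F4 | step 3 | methyl (R)-2-hydroxy-2-[3-methoxy-4-(triisopropylsilyloxy)phenyl]acetate | COC(=O)[C@H](O)c1ccc(O[Si](C(C)C)(C(C)C)C(C)C)c(OC)c1
F5 | step 3 | (E)-4-(3-bromoprop-1-en-1-yl)-1,2-dimethoxybenzene | COc1ccc(/C=C/CBr)cc1OC
F6 | step 5 | N-methoxy-N-methyl-2-[3-methoxy-4-(triisopropylsilyloxy)phenyl]acetamide | CON(C)C(=O)Cc1ccc(O[Si](C(C)C)(C(C)C)C(C)C)c(OC)c1
F7 | step 5 | 1-(methoxymethoxy)-3-[3-methoxy-4-(triisopropylsilyloxy)phenyl]propan-2-one | COCOCC(=O)Cc1ccc(O[Si](C(C)C)(C(C)C)C(C)C)c(OC)c1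
F8 | step 5 | 1-diazo-3-(methoxymethoxy)-1-[3-methoxy-4-(triisopropylsilyloxy)phenyl]propan-2-one | COCOCC(=O)C(=[N+]=[N-])c1ccc(O[Si](C(C)C)(C(C)C)C(C)C)c(OC)c1
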